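The route rests on the C2–C3 single bond of the ten-membered carbocycle, the CH2–CH2 link between the C1=C10 and C4=C5 alkenes (germacrane numbering). A twelve-membered macrolactone, in which C3 is joined through O–C(=O) to a phenylsulfonyl-bearing C2, is treated with Pd(0): ionisation of the allylic C3–O bond, loss of CO2 and collapse of the ion pair form C2–C3 and contract the ring to the ten-membered carbocycle in one operation. Both alkene geometries are set earlier: C1=C10 by carboalumination, C4=C5 by a silicon-tethered ring-closing metathesis whose seven-membered silaketal also protects O-6 and O-15. C7/C8 come from an Evans aldol–lactonisation, C6 from a Felkin vinyl addition.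

Key step: step 13

Remark on numbering: germacrane numbering is used in the text (ring C1–C10 with C1=C10 and C4=C5; C6 carries the ester oxygen, C8 the lactone oxygen; C11–C13 are the lactone carbons outside the ring, C14 is the methyl carbon on C10, C15 the CH2O carbon on C4); "target configuration" means the spatial arrangement at C6, C7 and C8 shown by the SMILES of 31.
Assumption: metal enolates, carbanions and organometallic species that are generated and consumed within one operation are treated as reactive species and carry no number; covalent intermediates of telescoped operations are numbered.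

Step 1
Reactants: 1 but-3-yn-1-ol
Product: 2 (2E)-3-methylpent-2-ene-1,5-diol
Conditions: AlMe3 (3 equiv), Cp2ZrCl2 (25 mol%), CH2Cl2, 0 °C → rt; then n-BuLi, THF, −30 °C; (CH2O)n, rt
Reagents that add atoms: trimethylaluminium, C[Al](C)C; paraformaldehyde (as formaldehyde), C=O
Why: Zr-catalysed syn-carboalumination of the terminal alkyne puts CH3 on the internal carbon with Al cis to it, and hydroxymethylation of the alkenylalanate should proceed with retention, which sets the E trisubstituted alkene that becomes C1=C10.

Step 2
Reactants: 2 (2E)-3-methylpent-2-ene-1,5-diol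
Product: 3 (3E)-3-methyl-5-(phenylsulfonyl)pent-3-en-1-ol
Conditions: PhSO2H, Pd(PPh3)4 (5 mol%), THF, rt
Reagents that add atoms: benzenesulfinic acid, O=S(O)c1ccccc1
Why: Pd(0)-catalysed dehydrative allylic substitution (Tsuji–Trost) ionises only the allylic C–OH, and the sulfinate should add at the unsubstituted terminus of the π-allyl to give the linear allyl sulfone with the E alkene retained, since syn/anti exchange would need a tertiary σ-allyl; the homoallylic alcohol is not touched.

Step 3
Reactants: 3 (3E)-3-methyl-5-(phenylsulfonyl)pent-3-en-1-ol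
Product: 4 (3E)-3-methyl-5-(phenylsulfonyl)pent-3-enal
Conditions: Dess–Martin periodinane, NaHCO3, CH2Cl2, 0 °C
Reagents that add atoms: none
Why: Dess–Martin oxidation under bicarbonate buffer should give the β,γ-unsaturated aldehyde without migration of the alkene into conjugation; the aldehyde is used at once.

Step 4
Reactants: 5 (4R)-4-benzyl-1,3-oxazolidin-2-one; 6 methyl 4-chloro-4-oxobutanoate
Product: 7 methyl 4-[(4R)-4-benzyl-2-oxo-1,3-oxazolidin-3-yl]-4-oxobutanoate
Conditions: n-BuLi, THF, −78 °C; then 6, −78 → 0 °C
Reagents that add atoms: none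
Why: N-acylation of the lithiated oxazolidinone by the acid chloride gives the Evans imide, the methyl ester being inert at −78 °C.

Step 5
Reactants: 7 methyl 4-[(4R)-4-benzyl-2-oxo-1,3-oxazolidin-3-yl]-4-oxobutanoate; 4 (3E)-3-methyl-5-(phenylsulfonyl)pent-3-enal
Product: 9 trans-γ-lactone imide, via syn-aldol adduct 8 (not isolated)
Conditions: Bu2BOTf, i-Pr2NEt, CH2Cl2, −78 → 0 °C; 4, −78 → 0 °C; then CSA (cat.), CH2Cl2, rt
Reagents that add atoms: none
Why: Evans boron aldol through the Z-enolate and a Zimmerman–Traxler chair, in which the (4R)-benzyl auxiliary blocks one enolate face, should give the Evans-syn adduct and so set C7 and C8 in the target configuration, and acid-catalysed attack of the C8 hydroxyl on the methyl ester then closes the trans γ-lactone.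

Step 6
Reactants: 9 trans-γ-lactone imide
Product: 10 S-ethyl (2S,3R)-2-[(2E)-2-methyl-4-(phenylsulfonyl)but-2-en-1-yl]-5-oxooxolane-3-carbothioate
Conditions: EtSH, n-BuLi, THF, 0 °C
Reagents that add atoms: ethanethiol, CCS
Why: Transacylation of the activated exocyclic imide carbonyl by lithium ethanethiolate should give the thioester and return the auxiliary, the weakly basic thiolate leaving C7 and the lactone intact.

Step 7
Reactants: 10 S-ethyl thioester
Product: 11 (2S,3R)-2-[(2E)-2-methyl-4-(phenylsulfonyl)but-2-en-1-yl]-5-oxooxolane-3-carbaldehyde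
Conditions: Et3SiH, 10% Pd/C, acetone, rt
Reagents that add atoms: none
Why: Fukuyama reduction (Pd-catalysed hydrosilane reduction of a thioester) stops at the aldehyde under neutral conditions, so the α-stereocentre C7 should not epimerise and the trisubstituted alkene, sulfone and lactone are not touched.

Step 8
Reactants: 11 lactone aldehyde
Product: 12 (4S,5S)-4-[(1R)-1-hydroxyprop-2-en-1-yl]-5-[(2E)-2-methyl-4-(phenylsulfonyl)but-2-en-1-yl]oxolan-2-one
Conditions: CH2=CHMgBr, THF, −78 °C
Reagents that add atoms: vinylmagnesium bromide, C=C[Mg]Br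
Why: Felkin–Anh addition of the vinyl Grignard reagent to the α-branched aldehyde (the C8 branch is the large group anti to the nucleophile) should deliver the vinyl group to the Re face and set C6 in the target configuration, while at −78 °C the aldehyde reacts far faster than the lactone or the sulfone α-CH2.

Step 9
Reactants: 12 vinyl carbinol; 13 2-methylidenepropane-1,3-diol
Product: 15 mixed silaketal diene, via chlorosilane 14 (not isolated)
Conditions: i-Pr2SiCl2, imidazole, CH2Cl2, 0 °C; then 13 (5 equiv), imidazole, 0 °C → rt
Reagents that add atoms: dichlorodi(propan-2-yl)silane, CC(C)[Si](Cl)(Cl)C(C)C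
Why: Stepwise silyl ether formation: the hindered secondary C6 hydroxyl gives the mono-alkoxychlorosilane, which is then capped by one hydroxyl of the excess symmetric diol to give the mixed silaketal (temporary silicon tether).

Step 10
Reactants: 15 mixed silaketal diene
Product: 16 seven-membered silaketal with free C3 hydroxyl
Conditions: Grubbs II catalyst (5 mol%), toluene, 80 °C
Reagents that add atoms: none
Why: Silicon-tethered ring-closing metathesis joins the vinyl group and the 1,1-disubstituted alkene in a seven-membered dioxasilepine, whose ring size forces the C15 and C6 oxygens cis on the new trisubstituted C4=C5 alkene, which is the geometry of the target (C3 trans to C6).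

Step 11
Reactants: 16 seven-membered silaketal with free C3 hydroxyl
Product: 17 α-sulfonyl carboxylic acid (C2 epimers)
Conditions: LiHMDS (2.2 equiv), THF, −78 °C; CO2; then 1 M HCl (0 °C, to pH 3)
Reagents that add atoms: carbon dioxide, O=C=O
Why: LiHMDS deprotonates the hydroxyl and then the allylic sulfone CH2, the most acidic C–H, and the α-sulfonyl carbanion should be carboxylated at its α-carbon by CO2 (the O-carbonate is lost on acidification), giving the acid as an inconsequential mixture of C2 epimers; −78 °C suppresses lactone enolisation and transsilylation.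

Step 12
Reactants: 17 α-sulfonyl carboxylic acid
Product: 18 twelve-membered macrolactone (C2 epimers)
Conditions: DIC, DMAP (cat.), CH2Cl2, rt, slow addition (0.002 M)
Reagents that add atoms: none
Why: Carbodiimide/DMAP macrolactonisation (Steglich–Keck conditions) under high dilution should esterify the primary allylic C3 hydroxyl with the C2 carboxyl and close the twelve-membered allyl α-sulfonyl ester.

Step 13
Reactants: 18 twelve-membered macrolactone
Product: 19 ring-contracted ten-membered sulfone (C2 epimers)
Conditions: Pd(PPh3)4 (10 mol%), toluene, 80 °C, 0.005 M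
Reagents that add atoms: none
Why: Pd(0) ionises the allylic C3–O bond of the macrolactone to a π-allyl–Pd cation (C3–C4–C5) paired with the α-sulfonyl carboxylate, which loses CO2 to give a sulfonyl- and allyl-stabilised carbanion at C2 that recombines with the exocyclic CH2 terminus C3, so that the C(=O)–O unit leaves the twelve-membered ring as CO2 and the C2–C3 bond of the ten-membered carbocycle is formed. The closest known reaction type is the Pd-catalysed decarboxylative allylation of allyl α-sulfonyl esters (Tsuji–Trost manifold), run here within a lactone ring. The ten-membered ring closes by attack of C2 on the CH2 terminus of the π-allyl inside the contact ion pair (exo with respect to the allyl unit, which restores the C4=C5 alkene in the silaketal ring); C-allylation before loss of CO2 would reach the same product after decarboxylation. The only new stereocentre, C2, is not controlled and is removed in step 14. The step needs attack at C3 and not at C5 (C5 is a hindered ring carbon and its attack would give an eight-membered ring containing the E alkene), α- and not γ-attack of the sulfonyl allyl anion, retention of both alkene geometries (C1=C10 stays localised next to the sulfone-stabilised carbon, C4=C5 is locked in the seven-membered silaketal so that the π-allyl cannot undergo syn/anti exchange) and ring closure instead of oligomerisation, which high dilution in a non-polar solvent and the tight ion pair should secure.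

Step 14
Reactants: 19 ring-contracted ten-membered sulfone
Product: 20 desulfonylated silaketal lactone
Conditions: Pd(PPh3)4 (10 mol%), NaBH4, THF/i-PrOH, 0 °C → rt
Reagents that add atoms: none
Why: Pd(0)-catalysed hydride reduction of the allylic sulfone (Tsuji–Trost-type hydrogenolysis): the sulfinate is ionised to a π-allyl and borohydride should deliver hydride to the less substituted C2 terminus, which keeps the C1=C10 position and its E geometry (exchange at the fully substituted C10 terminus is slow), and NaBH4 spares the lactone and the silaketal.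

Step 15
Reactants: 20 desulfonylated silaketal lactone
Product: 23 α-methylene lactone silaketal, via Mannich base 21 (not isolated), via ammonium iodide 22 (not isolated)
Conditions: LDA, THF, −78 °C; CH2=NMe2+ I−, −78 °C → rt; MeI, MeOH, rt; NaHCO3 (aq), CH2Cl2
Reagents that add atoms: N,N-dimethylmethylideneammonium iodide (Eschenmoser's salt), C=[N+](C)C.[I-]; iodomethane, CI (its methyl group is carried only by intermediate 22)
Why: α-Methylenation of the γ-lactone by enolate Mannich reaction with Eschenmoser's salt, quaternisation and base-induced elimination of trimethylamine should create the exocyclic C11=C13 alkene without touching any stereocentre.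

Step 16
Reactants: 23 α-methylene lactone silaketal
Product: 24 6,15-diol (6-O-deacyl target)
Conditions: HF·pyridine, pyridine/THF, 0 °C
Reagents that add atoms: none
Why: Fluoride-mediated cleavage of both Si–O bonds of the silaketal (desilylation) under pyridine-buffered conditions should free the 6- and 15-hydroxyls without acid-induced transannular cyclisation of the 1,5-diene.

Step 17
Reactants: 24 6,15-diol
Product: 25 15-O-TBS ether of 24
Conditions: TBSCl (1.05 equiv), imidazole, CH2Cl2, −20 °C
Reagents that add atoms: tert-butyl(chloro)dimethylsilane, CC(C)(C)[Si](C)(C)Cl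
Why: Kinetically selective silylation of the primary allylic C15 hydroxyl over the hindered secondary C6 hydroxyl at low temperature.

Step 18
Reactants: 26 (tert-butyldimethylsilyloxy)acetaldehyde; 27 ethyl 2-(triphenyl-λ5-phosphanylidene)propanoate
Product: 28 ethyl (2E)-4-[(tert-butyldimethylsilyl)oxy]-2-methylbut-2-enoate
Conditions: CH2Cl2, rt
Reagents that add atoms: none
Why: Wittig olefination with the stabilised α-branched ylide should give the E trisubstituted enoate (C=O trans to CH2OTBS).

Step 19
Reactants: 28 ethyl (2E)-4-[(tert-butyldimethylsilyl)oxy]-2-methylbut-2-enoate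
Product: 29 (2E)-4-[(tert-butyldimethylsilyl)oxy]-2-methylbut-2-enoic acid
Conditions: LiOH, THF/H2O, rt; then 1 M HCl to pH 4
Reagents that add atoms: water (as LiOH/H2O), O
Why: Saponification of the ethyl ester with LiOH leaves the primary TBS ether and the alkene geometry unchanged.

Step 20
Reactants: 25 15-O-TBS ether of 24; 29 (2E)-4-[(tert-butyldimethylsilyl)oxy]-2-methylbut-2-enoic acid
Product: 30 bis-TBS ether of the target
Conditions: DIC, DMAP, CH2Cl2, 0 °C → rt
Reagents that add atoms: none
Why: Steglich esterification (carbodiimide activation, DMAP acyl transfer) should acylate the free secondary C6 hydroxyl with retention of configuration at C6.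

Step 21
Reactants: 30 bis-TBS ether of the target
Product: 31 target CNP0344932.1
Conditions: HF·pyridine, THF, 0 °C → rt
Reagents that add atoms: none
Why: Global desilylation with HF·pyridine should remove both TBS ethers and leave the two esters, the α-methylene lactone and the acid-sensitive diene intact.

Compound list
1 | but-3-yn-1-ol | C#CCCO | starting material
2 | (2E)-3-methylpent-2-ene-1,5-diol | OCC/C(C)=C/CO | intermediate
3 | (3E)-3-methyl-5-(phenylsulfonyl)pent-3-en-1-ol | OCC/C(C)=C/CS(=O)(=O)c1ccccc1 | intermediate
4 | (3E)-3-methyl-5-(phenylsulfonyl)pent-3-enal | O=CC/C(C)=C/CS(=O)(=O)c1ccccc1 | intermediate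
5 | (4R)-4-benzyl-1,3-oxazolidin-2-one | O=C1OC[C@@H](Cc2ccccc2)N1 | starting material
6 | methyl 4-chloro-4-oxobutanoate | COC(=O)CCC(=O)Cl | starting material
7 | methyl 4-[(4R)-4-benzyl-2-oxo-1,3-oxazolidin-3-yl]-4-oxobutanoate | COC(=O)CCC(=O)N1[C@H](Cc2ccccc2)COC1=O | intermediate
8 | syn-aldol adduct: methyl (3R,4S,6E)-3-{[(4R)-4-benzyl-2-oxo-1,3-oxazolidin-3-yl]carbonyl}-4-hydroxy-6-methyl-8-(phenylsulfonyl)oct-6-enoate | COC(=O)C[C@@H](C(=O)N1[C@H](Cc2ccccc2)COC1=O)[C@@H](O)C/C(C)=C/CS(=O)(=O)c1ccccc1 | intermediate
9 | trans-γ-lactone imide: (4R)-4-benzyl-3-{[(2S,3R)-2-[(2E)-2-methyl-4-(phenylsulfonyl)but-2-en-1-yl]-5-oxooxolan-3-yl]carbonyl}-1,3-oxazolidin-2-one | O=C1C[C@@H](C(=O)N2[C@H](Cc3ccccc3)COC2=O)[C@H](C/C(C)=C/CS(=O)(=O)c2ccccc2)O1 | intermediate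
10 | S-ethyl (2S,3R)-2-[(2E)-2-methyl-4-(phenylsulfonyl)but-2-en-1-yl]-5-oxooxolane-3-carbothioate | O=C1C[C@@H](C(=O)SCC)[C@H](C/C(C)=C/CS(=O)(=O)c2ccccc2)O1 | intermediate
11 | (2S,3R)-2-[(2E)-2-methyl-4-(phenylsulfonyl)but-2-en-1-yl]-5-oxooxolane-3-carbaldehyde | O=C1C[C@@H](C=O)[C@H](C/C(C)=C/CS(=O)(=O)c2ccccc2)O1 | intermediate
12 | (4S,5S)-4-[(1R)-1-hydroxyprop-2-en-1-yl]-5-[(2E)-2-methyl-4-(phenylsulfonyl)but-2-en-1-yl]oxolan-2-one | O=C1C[C@@H]([C@H](O)C=C)[C@H](C/C(C)=C/CS(=O)(=O)c2ccccc2)O1 | intermediate
13 | 2-methylidenepropane-1,3-diol | C=C(CO)CO | starting material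
14 | chlorosilane: 12 with C6–O–Si(i-Pr)2Cl, other centres as in 12 | O=C1C[C@@H]([C@H](O[Si](Cl)(C(C)C)C(C)C)C=C)[C@H](C/C(C)=C/CS(=O)(=O)c2ccccc2)O1 | intermediate
15 | mixed silaketal diene: 12 with C6–O–Si(i-Pr)2–O–CH2–C(=CH2)–CH2OH, other centres as in 12 | O=C1C[C@@H]([C@H](O[Si](C(C)C)(C(C)C)OCC(=C)CO)C=C)[C@H](C/C(C)=C/CS(=O)(=O)c2ccccc2)O1 | intermediate
16 | RCM product: trans-γ-lactone of 12 whose C7 carries a 6-(hydroxymethyl)-2,2-di(propan-2-yl)-4,7-dihydro-1,3,2-dioxasilepin-4-yl ring (Si bridges O-6 and O-15, C4=C5 in that ring, C3 is the CH2OH carbon); C6, C7, C8 in the target configuration | O=C1C[C@@H]([C@@H]3O[Si](C(C)C)(C(C)C)OCC(CO)=C3)[C@H](C/C(C)=C/CS(=O)(=O)c2ccccc2)O1 | intermediate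
17 | α-sulfonyl acid: 16 with CO2H on C2 (C2 epimers) | O=C1C[C@@H]([C@@H]3O[Si](C(C)C)(C(C)C)OCC(CO)=C3)[C@H](C/C(C)=C/C(C(=O)O)S(=O)(=O)c2ccccc2)O1 | intermediate
18 | twelve-membered macrolactone: C2 carboxyl of 17 esterified by the C3 oxygen (ring C1, C2, C(=O), O, C3–C10; 1(10)E; C2 epimers) | O=C1C[C@H]2[C@@H]3O[Si](C(C)C)(C(C)C)OCC(COC(=O)C(S(=O)(=O)c4ccccc4)/C=C(C)/C[C@@H]2O1)=C3 | intermediate
19 | ring-contracted sulfone: ten-membered carbocycle C1–C10 with PhSO2 on C2, 1(10)E alkene, C4=C5 within the silaketal, trans-fused 12,8-lactone; C6, C7, C8 in the target configuration; C2 epimers | O=C1C[C@H]2[C@@H]3O[Si](C(C)C)(C(C)C)OCC(CC(S(=O)(=O)c4ccccc4)/C=C(C)/C[C@@H]2O1)=C3 | intermediate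
20 | 19 without the sulfonyl group (C2 = CH2) | O=C1C[C@H]2[C@@H]3O[Si](C(C)C)(C(C)C)OCC(CC/C=C(C)/C[C@@H]2O1)=C3 | intermediate
21 | Mannich base: 20 with CH2NMe2 on C11 (C11 epimers) | O=C1C(CN(C)C)[C@H]2[C@@H]3O[Si](C(C)C)(C(C)C)OCC(CC/C=C(C)/C[C@@H]2O1)=C3 | intermediate
22 | methiodide of 21 (trimethylammonium iodide) | O=C1C(C[N+](C)(C)C)[C@H]2[C@@H]3O[Si](C(C)C)(C(C)C)OCC(CC/C=C(C)/C[C@@H]2O1)=C3.[I-] | intermediate
23 | α-methylene lactone silaketal: 20 with exocyclic C11=C13H2 | O=C1C(=C)[C@H]2[C@@H]3O[Si](C(C)C)(C(C)C)OCC(CC/C=C(C)/C[C@@H]2O1)=C3 | intermediate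
24 | 6-O-deacyl target: 6,15-dihydroxygermacra-1(10)E,4Z,11(13)-trien-12,8-olide, target configuration at C6, C7, C8 | C=C1C(=O)O[C@H]2C/C(C)=C/CC/C(CO)=C/[C@@H](O)[C@H]12 | intermediate
25 | 15-O-tert-butyldimethylsilyl ether of 24 | C=C1C(=O)O[C@H]2C/C(C)=C/CC/C(CO[Si](C)(C)C(C)(C)C)=C/[C@@H](O)[C@H]12 | intermediate
26 | (tert-butyldimethylsilyloxy)acetaldehyde | O=CCO[Si](C)(C)C(C)(C)C | starting material
27 | ethyl 2-(triphenyl-λ5-phosphanylidene)propanoate | CCOC(=O)C(C)=P(c1ccccc1)(c1ccccc1)c1ccccc1 | starting material
28 | ethyl (2E)-4-[(tert-butyldimethylsilyl)oxy]-2-methylbut-2-enoate | CCOC(=O)/C(C)=C/CO[Si](C)(C)C(C)(C)C | intermediate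
29 | (2E)-4-[(tert-butyldimethylsilyl)oxy]-2-methylbut-2-enoic acid | OC(=O)/C(C)=C/CO[Si](C)(C)C(C)(C)C | intermediate
30 | bis-TBS ether of the target (15-OTBS and side-chain 4'-OTBS) | C=C1C(=O)O[C@H]2C/C(C)=C/CC/C(CO[Si](C)(C)C(C)(C)C)=C/[C@@H](OC(=O)/C(C)=C/CO[Si](C)(C)C(C)(C)C)[C@H]12 | intermediate
31 | (6R,7R,8S)-15-hydroxy-6-{[(2E)-4-hydroxy-2-methylbut-2-enoyl]oxy}germacra-1(10)E,4Z,11(13)-trien-12,8-olide (CNP0344932.1) | C=C1C(=O)O[C@H]2C/C(C)=C/CC/C(CO)=C/[C@@H](OC(=O)/C(C)=C/CO)[C@H]12 | target

Total step count: 21. Longest linear sequence: 18 steps (steps 1–3, 5–17, 20 and 21).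

Steps most likely to fail

Step 13. The zwitterion may be captured between molecules (oligomers) or the sulfonyl carbanion may be protonated by the acidic C2–H of unreacted 18 before the ring closes, or decarboxylation may lag behind return of the carboxylate. The fallback makes the C2–C3 bond by intramolecular alkylation of the sulfonyl carbanion. It sets out from 16, which is converted with CBr4/PPh3 (CH2Cl2, 0 °C) into the allylic bromide F1. F1 is cyclised with LiHMDS (1.05 equiv, THF, −78 → −20 °C, 0.002 M) to give 19, where the route is rejoined.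

Step 11. Deprotonation may stray to the lactone α-CH2, the lithium alkoxide may transsilylate the silaketal, or the free acid may lose CO2 on work-up. The fallback avoids both the free alkoxide and the free acid. It sets out from 16, which is treated with 1,1'-carbonyldiimidazole (CH2Cl2, rt) to give the alkoxycarbonylimidazole F2. The sulfonyl carbanion of F2 (LiHMDS, 2.1 equiv, THF, −78 °C, 0.002 M) is then acylated intramolecularly with loss of imidazolide (Claisen-type C-acylation), which should give the macrolactone 18 directly; the route is rejoined at 18 and step 12 is not needed.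

Step 14. Hydride may be delivered to the wrong allyl terminus or β-hydride elimination may intervene (alkene transposition or diene formation), or ionisation of the sulfone may be too slow with borohydride. The fallback sets out from 19 and uses LiBHEt3 with PdCl2(dppp) (THF, 0 °C), accepting that the lactone is reduced at the same time, to give the desulfonylated diol F3. TEMPO/PhI(OAc)2 (CH2Cl2, rt) then oxidises the primary alcohol selectively through the lactol back to the lactone 20, where the route is rejoined.

Further compounds
F1 | step 13 | allylic bromide: 16 with C3–Br in place of C3–OH | O=C1C[C@@H]([C@@H]3O[Si](C(C)C)(C(C)C)OCC(CBr)=C3)[C@H](C/C(C)=C/CS(=O)(=O)c2ccccc2)O1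
F2 | step 11 | alkoxycarbonylimidazole: 16 with C3–O–C(=O)–imidazol-1-yl | O=C1C[C@@H]([C@@H]3O[Si](C(C)C)(C(C)C)OCC(COC(=O)n4ccnc4)=C3)[C@H](C/C(C)=C/CS(=O)(=O)c2ccccc2)O1
F3 | step 14 | desulfonylated diol: 20 with the lactone reduced to C12H2OH and C8–OH | OCC[C@H]1[C@@H]3O[Si](C(C)C)(C(C)C)OCC(CC/C=C(C)/C[C@@H]1O)=C3
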